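**Strategy.** Everything rests on cutting the aryl ether bond O1–C8a of ring C. The plan exploits that C8a lies para to the free C6–OH. Ring A is therefore a hydroquinone monoether, and a C8a–H phenol can be made electrophilic at C8a by two-electron oxidation. The key step dearomatises ring A to an orthoquinone monoketal, then lets the C2 carbinol oxygen attack C8a with loss of methanol and rearomatisation. This is a C–H to C–O ring closure that needs no halogen, base or protecting group and leaves C2 untouched. Its precursor is the open-chain (S)-β-hydroxy ketone 8, reached in three steps from syringol and veratraldehyde through a chalcone and an enantioselective copper-catalysed β-borylation.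

Key step: step 4

Assumption: the (R,R)-bipyridine ligand of step 3 is taken to deliver boron to the alkene face that leads to the S carbinol. The mirror-image ligand is equally accessible and is used instead if a configuration check on 8 shows the opposite sense.

Step 1
Reactants: 1 2,6-dimethoxyphenol (syringol)
Product: 3 3-acetyl-2,6-dimethoxyphenyl acetate, via 2,6-dimethoxyphenyl acetate 2 (not isolated)
Conditions: Ac2O (3 equiv), Sc(OTf)3 (10 mol%), MeNO2, rt then 50 °C
Reagents that add atoms: acetic anhydride CC(=O)OC(C)=O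
Why: Sc(OTf)3 first catalyses O-acetylation and then Friedel–Crafts acylation, in which the two methoxy groups of 2 steer the acylium ion to C3 (ortho to one, para to the other) because the acetate is only a weak donor, while the catalytic Lewis acid should spare the methyl ethers.

Step 2
Reactants: 3 3-acetyl-2,6-dimethoxyphenyl acetate; 4 3,4-dimethoxybenzaldehyde (veratraldehyde)
Product: 6 (E)-3-(3,4-dimethoxyphenyl)-1-(3-hydroxy-2,4-dimethoxyphenyl)prop-2-en-1-one, via 1-(3-hydroxy-2,4-dimethoxyphenyl)ethanone 5 (not isolated)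
Conditions: KOH (4 equiv), EtOH, rt; then 1 M HCl
Reagents that add atoms: none
Why: Ethanolic KOH cleaves the aryl acetate and the methyl ketone enolate of 5 then undergoes Claisen–Schmidt condensation with the non-enolisable aldehyde 4, the E1cB dehydration giving the thermodynamically preferred E enone.

Step 3
Reactants: 6 (E)-3-(3,4-dimethoxyphenyl)-1-(3-hydroxy-2,4-dimethoxyphenyl)prop-2-en-1-one
Product: 8 (3S)-3-(3,4-dimethoxyphenyl)-3-hydroxy-1-(3-hydroxy-2,4-dimethoxyphenyl)propan-1-one, via (S)-β-boryl ketone 7 (not isolated)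
Conditions: B2pin2 (1.2 equiv), Cu(OAc)2 (5 mol%), (R,R)-6,6'-bis(1-hydroxy-2,2-dimethylpropyl)-2,2'-bipyridine (6 mol%), H2O, 5 °C; then NaBO3·4H2O, THF–H2O, rt
Reagents that add atoms: bis(pinacolato)diboron CC1(C)OB(OC1(C)C)B1OC(C)(C)C(C)(C)O1 (boryl group of 7); sodium perborate [Na+].[O-]OB=O (carbinol oxygen of 8)
Why: This is the copper-catalysed enantioselective conjugate borylation of a chalcone in water, a protic medium in which the free phenol should be harmless; the chiral bipyridine–copper boryl species selects the alkene face and sets the C–B centre, and perborate oxidation replaces boron by oxygen with retention to give the S carbinol.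

Step 4
Reactants: 8 (3S)-3-(3,4-dimethoxyphenyl)-3-hydroxy-1-(3-hydroxy-2,4-dimethoxyphenyl)propan-1-one
Product: 11 (2S)-2-(3,4-dimethoxyphenyl)-6-hydroxy-5,7-dimethoxychroman-4-one, via orthoquinone monoketal 9 (not isolated), via cross-conjugated dienone 10 (not isolated)
Conditions: PhI(OAc)2 (1.0 equiv), MeOH, −10 °C; cold evaporation; then C6F5CO2H (10 mol%), 4 Å MS, CH2Cl2–HFIP (1,1,1,3,3,3-hexafluoropropan-2-ol) 4:1, 2 mM, 0 °C
Reagents that add atoms: methanol CO (second ketal methoxy group of 9; one methoxy group leaves again)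
Why: Proposed new method: PhI(OAc)2 binds the C6–OH of ring A and solvent methanol traps the phenoxenium ion at the methoxy-bearing ortho carbon C7, which stores the two-electron oxidation in ketal 9 (stable to methanol and acetic acid) and consumes the oxidant before any of the more easily oxidised phenol 11 exists; the acid in HFIP then re-ionises the ketal and the C2–OH attacks the para carbon C8a of the pentadienyl cation in an SN1'-type step to give dienone 10, which tautomerises irreversibly to 11. The closest known reaction types are the formation of orthoquinone monoketals from 2-methoxyphenols with PhI(OAc)2 in methanol, the acid-promoted substitution of quinone monoacetals by nucleophiles in HFIP with rearomatisation, and the oxygen heterocyclisation of orthoquinol acetates that carry a tethered alcohol, but a para-selective closure by a free secondary alcohol on such a ketal has not been shown. Ring C closes in a 6-exo-trig mode, because the attacked C8a=C8 bond lies outside the new ring. No lasting stereocentre is formed (C8a of 10 becomes planar again) and no bond at C2 is touched, so the S configuration of 8 is carried into 11. Chemoselectivity for ring A over the electron-rich ring B rests on the free phenol, the only group that can bind the iodane, and site selectivity rests on the tether, which reaches only C5 and C8a: attack at C5 gives a mixed ketal that re-opens, whereas attack at C8a is locked by aromatisation. Removal of methanol, high dilution and molecular sieves should suppress capture of the cation by methanol or water, its coupling with 11 and Diels–Alder dimerisation of 9.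

**Compound list**
1 | 2,6-dimethoxyphenol (syringol) | COc1cccc(OC)c1O | starting material
2 | 2,6-dimethoxyphenyl acetate | CC(=O)Oc1c(OC)cccc1OC | intermediate
3 | 3-acetyl-2,6-dimethoxyphenyl acetate | CC(=O)Oc1c(OC)ccc(C(C)=O)c1OC | intermediate
4 | 3,4-dimethoxybenzaldehyde (veratraldehyde) | COc1ccc(C=O)cc1OC | starting material
5 | 1-(3-hydroxy-2,4-dimethoxyphenyl)ethanone | CC(=O)c1ccc(OC)c(O)c1OC | intermediate
6 | (E)-3-(3,4-dimethoxyphenyl)-1-(3-hydroxy-2,4-dimethoxyphenyl)prop-2-en-1-one | COc1ccc(/C=C/C(=O)c2ccc(OC)c(O)c2OC)cc1OC | intermediate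
7 | (3S)-3-(3,4-dimethoxyphenyl)-1-(3-hydroxy-2,4-dimethoxyphenyl)-3-(4,4,5,5-tetramethyl-1,3,2-dioxaborolan-2-yl)propan-1-one | COc1ccc([C@H](CC(=O)c2ccc(OC)c(O)c2OC)B2OC(C)(C)C(C)(C)O2)cc1OC | intermediate
8 | (3S)-3-(3,4-dimethoxyphenyl)-3-hydroxy-1-(3-hydroxy-2,4-dimethoxyphenyl)propan-1-one | COc1ccc([C@H](CC(=O)c2ccc(OC)c(O)c2OC)O)cc1OC | intermediate
9 | 3-[(3S)-3-(3,4-dimethoxyphenyl)-3-hydroxypropanoyl]-2,6,6-trimethoxycyclohexa-2,4-dien-1-one | COc1ccc([C@H](CC(=O)C2=C(OC)C(=O)C(OC)(OC)C=C2)O)cc1OC | intermediate
10 | (2S)-2-(3,4-dimethoxyphenyl)-5,7-dimethoxy-2,3-dihydro-8aH-chromene-4,6-dione (8a-H tautomer of 11, C8a configuration open) | COc1ccc([C@@H]2CC(=O)C3=C(OC)C(=O)C(OC)=CC3O2)cc1OC | intermediate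
11 | (2S)-2-(3,4-dimethoxyphenyl)-6-hydroxy-5,7-dimethoxychroman-4-one | COc1ccc([C@@H]2CC(=O)c3c(cc(OC)c(O)c3OC)O2)cc1OC | target

**Total steps:** 4. **Longest linear sequence:** 4 (1 → 3 → 6 → 8 → 11).

**Steps most likely to fail**

Step 4.
- What may go wrong: over-oxidation, if ring closure or methanol capture at C8a starts while oxidant is still present; Diels–Alder dimerisation of the dienone during the solvent change; acid ionisation of the electron-rich benzylic carbinol, with loss of configuration or dehydration.
- The fallback forms the same bond by known palladium-catalysed aryl etherification. It sets out from 1 and comes back at 11.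
- NBS in MeCN brominates 1 para to the hydroxyl to give 4-bromo-2,6-dimethoxyphenol F1. Ac2O/pyridine gives 4-bromo-2,6-dimethoxyphenyl acetate F2. AcCl/SnCl4 acylates one of the two equivalent free positions to give 3-acetyl-4-bromo-2,6-dimethoxyphenyl acetate F3, which places bromine on the future C8a.
- KOH/EtOH with 4 gives, through 1-(6-bromo-3-hydroxy-2,4-dimethoxyphenyl)ethanone F4, the bromochalcone F5. BnBr/K2CO3 converts it into the benzyl ether F6.
- Borylation as in step 3 gives the (S)-boronate F7, and perborate gives the (S)-β-hydroxy ketone F8. NaBH4 removes the base-sensitive aldol motif by giving the 1,3-diol F9 (both C1 epimers, which is inconsequential).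
- Pd(OAc)2, 2-(di-tert-butylphosphino)-1,1'-binaphthyl, Cs2CO3, toluene, 70 °C (Buchwald–Hartwig type) closes O1–C8a to the flavan-4-ol F10; the C4 hydroxyl cannot reach C8a. Dess–Martin periodinane gives the 6-O-benzyl flavanone F11, and H2, Pd/C returns 11.

Step 3.
- What may go wrong: poor facial selectivity on the electron-rich β-aryl enone, or slow turnover because the phenol binds copper or boron.
- The fallback replaces alkene functionalisation by an enantioselective C–C bond formation. It sets out from 3 and comes back at 8.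
- K2CO3/MeOH frees 5, which is isolated this time. TMSOTf/Et3N (2.2 equiv) gives the bis-silylated enol ether F12.
- A catalytic enantioselective Mukaiyama aldol addition to 4 follows (SiCl4, chiral binaphthyldiamine-derived bisphosphoramide 5 mol%, i-Pr2NEt, CH2Cl2, −78 °C). Aqueous KF/NaHCO3 work-up removes the silyl groups and gives 8.

Step 1.
- What may go wrong: incomplete C-acylation of the acetate-deactivated ring, migration of the O-acetyl group, or loss of the methyl ether ortho to the new ketone.
- The fallback builds the aryl ketone by halogen–metal exchange. It sets out from 1 and comes back at 6.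
- TBSCl/imidazole gives the silyl ether F13. NBS in MeCN brominates para to a methoxy group to give the bromide F14. n-BuLi (THF, −78 °C) followed by N-methoxy-N-methylacetamide gives the silyl-protected acetophenone F15.
- F15 enters step 2 in place of 3, since KOH/EtOH cleaves the aryl silyl ether just as it cleaves the acetate, and delivers 6.

**Further compounds**
F1 | step 4 | 4-bromo-2,6-dimethoxyphenol | COc1cc(Br)cc(OC)c1O
F2 | step 4 | 4-bromo-2,6-dimethoxyphenyl acetate | CC(=O)Oc1c(OC)cc(Br)cc1OC
F3 | step 4 | 3-acetyl-4-bromo-2,6-dimethoxyphenyl acetate | CC(=O)Oc1c(OC)cc(Br)c(C(C)=O)c1OC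
F4 | step 4 | 1-(6-bromo-3-hydroxy-2,4-dimethoxyphenyl)ethanone | CC(=O)c1c(Br)cc(OC)c(O)c1OC
F5 | step 4 | (E)-1-(6-bromo-3-hydroxy-2,4-dimethoxyphenyl)-3-(3,4-dimethoxyphenyl)prop-2-en-1-one (bromochalcone) | COc1ccc(/C=C/C(=O)c2c(Br)cc(OC)c(O)c2OC)cc1OC
F6 | step 4 | (E)-1-[3-(benzyloxy)-6-bromo-2,4-dimethoxyphenyl]-3-(3,4-dimethoxyphenyl)prop-2-en-1-one (benzyl ether) | COc1ccc(/C=C/C(=O)c2c(Br)cc(OC)c(OCc3ccccc3)c2OC)cc1OC
F7 | step 4 | (3S)-1-[3-(benzyloxy)-6-bromo-2,4-dimethoxyphenyl]-3-(3,4-dimethoxyphenyl)-3-(4,4,5,5-tetramethyl-1,3,2-dioxaborolan-2-yl)propan-1-one ((S)-boronate) | COc1ccc([C@H](CC(=O)c2c(Br)cc(OC)c(OCc3ccccc3)c2OC)B2OC(C)(C)C(C)(C)O2)cc1OC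
F8 | step 4 | (3S)-1-[3-(benzyloxy)-6-bromo-2,4-dimethoxyphenyl]-3-(3,4-dimethoxyphenyl)-3-hydroxypropan-1-one ((S)-β-hydroxy ketone) | COc1ccc([C@H](CC(=O)c2c(Br)cc(OC)c(OCc3ccccc3)c2OC)O)cc1OC
F9 | step 4 | (3S)-1-[3-(benzyloxy)-6-bromo-2,4-dimethoxyphenyl]-3-(3,4-dimethoxyphenyl)propane-1,3-diol (1,3-diol, C1 epimers) | COc1ccc([C@H](CC(O)c2c(Br)cc(OC)c(OCc3ccccc3)c2OC)O)cc1OC
F10 | step 4 | (2S)-6-(benzyloxy)-2-(3,4-dimethoxyphenyl)-5,7-dimethoxychroman-4-ol (flavan-4-ol, C4 epimers) | COc1ccc([C@@H]2CC(O)c3c(cc(OC)c(OCc4ccccc4)c3OC)O2)cc1OC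
F11 | step 4 | (2S)-6-(benzyloxy)-2-(3,4-dimethoxyphenyl)-5,7-dimethoxychroman-4-one (6-O-benzyl flavanone) | COc1ccc([C@@H]2CC(=O)c3c(cc(OC)c(OCc4ccccc4)c3OC)O2)cc1OC
F12 | step 3 | {1-[2,4-dimethoxy-3-(trimethylsilyloxy)phenyl]ethenyloxy}trimethylsilane (bis-silylated enol ether) | C=C(O[Si](C)(C)C)c1ccc(OC)c(O[Si](C)(C)C)c1OC
F13 | step 1 | tert-butyl(2,6-dimethoxyphenoxy)dimethylsilane (silyl ether) | COc1cccc(OC)c1O[Si](C)(C)C(C)(C)C
F14 | step 1 | (3-bromo-2,6-dimethoxyphenoxy)(tert-butyl)dimethylsilane (bromide) | COc1ccc(Br)c(OC)c1O[Si](C)(C)C(C)(C)C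
F15 | step 1 | 1-{3-[(tert-butyldimethylsilyl)oxy]-2,4-dimethoxyphenyl}ethanone (silyl-protected acetophenone) | CC(=O)c1ccc(OC)c(O[Si](C)(C)C(C)(C)C)c1OC
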